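## The problem

Target 15 is 9α,13-epoxy-8β-hydroxy-7-oxolabdan-15,16-olide, (5S,8R,9S,10S,13S). It is a trans-decalin (rings A and B) that carries at C9 a spiro oxolane (ring C: O, C9, C11, C12, C13), which at C13 is spiro-fused to a γ-lactone (ring D: C13, C14, C15, O, C16).

C8, C9 and C10 are contiguous and fully substituted. C8 is a tertiary carbinol next to the C7 ketone, and a cation at C9 is one 1,2-shift away from the C10 methyl.

The C8 hydroxyl (β) and the C9 oxygen (α) are both axial on ring B. This trans-diaxial pair is the imprint of an 8β,9β-epoxide opened at C9 from the α face, so C8 and C9 can be set together and stereospecifically once one face of a C8=C9 olefin is chosen.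

C5 and C10 can come from the chiral pool, and a C7 hydroxyl can steer the face at C8/C9, but nothing in the decalin reaches C13.

C13 is the hard centre. Its two ring D arms, C14 and C16, are both methylenes and differ only in their position relative to the ester oxygen, so a ring closure onto C13 has no basis for facial choice.

The feature that opens the problem is ring D itself. Deleting its ring oxygen joins C16 to C15 and gives a cyclobutanone (C13, C14, C15, C16) with a local mirror plane through C13 and C15, in which C13 is not a stereocentre. Inserting one oxygen atom between C15 and C16 re-creates ring D and C13 in the same event.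

Sensitive functions are the β-alkoxy lactone (base opens ring C by E1cB at C13), the α-ketol (base, glycol-cleaving oxidants) and the free tertiary alcohol.

## Retrosynthesis

**15 ⇒ 14.** The ring D oxygen is deleted (the O–C16 and O–C15 bonds are replaced by a C15–C16 bond), giving the spiro cyclobutanone 14. Against the neighbouring cuts (C13–O by oxa-Michael addition, or lactonisation of a preset C13 carbinol), this is the only one that removes the C13 stereocentre. The precursor has one stereocentre fewer and a four-carbon unit that is achiral. The forward reaction, a Baeyer–Villiger oxygen insertion, must select one of two diastereotopic methylenes (C16, on the C10 face of ring C) and must leave the C7 ketone alone.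

**14 ⇒ 13 ⇒ 11.** Diketone 14 is the double oxidation product of triol 13 (7β-OH, 8β-OH, 15-OH). In 13 the C9–O bond is cut: ring C is the product of a 5-exo opening of the 8β,9β-epoxide 12 by the C13 hydroxyl, and 12 comes from olefin triol 11 by epoxidation directed by the 7β-hydroxyl. This cut is preferred to oxa-Michael addition of O13 to an 8-en-7-one followed by enolate hydroxylation, because there the C8 configuration is not secured. It is also preferred to intermolecular hydrolysis of an epoxide at the neopentyl-like C9. The precursor 11 has no stereocentre at C8 or C9 and no ring C. The forward reaction must put the epoxide on the β face and open it at C9 with inversion, not at C8.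

**11 ⇒ 9 ⇒ 8.** The C7 oxygen is removed. The 7β-alcohol comes from enone 9 by 1,2-reduction, and 9 from the 8(9)-olefin 8 by allylic oxidation of the ring methylene C7. The C7 oxygen is needed twice: as the final ketone and, as the 7β-alcohol, as the handle that directs the epoxide to the β face against the C10 methyl. The forward oxidation must prefer C7 over C11 and C17.

**8 ⇒ 4 + 5.** The C12–C13 bond is cut. The alkyllithium from iodide 4 adds to the commercial cyclobutanone 5, which brings C13–C16 as an achiral block with C15 masked as a silyl ether. Cutting here keeps the decalin partner a simple primary iodide and makes the route convergent.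

**4 ⇒ 3 ⇒ 2 ⇒ 1.** Iodide 4 comes from alcohol 3, ester 2 and (+)-sclareolide 1. Sclareolide supplies rings A and B, C5, C10, the four methyls and C11/C12. Its lactone opening with loss of the C8 oxygen gives the 8(9)-olefin that all later chemistry uses.

## Roads not taken

**Alternative 1:** Cut the C13–O bond (the most obvious, biomimetic cut). The forward key step is 5-exo-trig oxa-Michael addition of the 9α-hydroxyl of hydroxy butenolide A1 (8β,9α-dihydroxy-7-oxolabd-13-en-15,16-olide) to C13.
- The two faces of the butenolide differ only through C8 and C10, four bonds away, and the addition is reversible, so a mixture of C13 epimers is to be expected.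
- A1 needs a free tertiary 9α-hydroxyl, which means intermolecular delivery of oxygen to the most hindered carbon of the molecule.
- A1 is a β-hydroxy ketone (C7=O, C9–OH) and is open to retro-aldol cleavage of C8–C9 under the basic conditions of the ring closure.
- The chosen plan makes the C9–O bond intramolecularly and stereospecifically, and makes C13 by reagent control.

**Alternative 2:** Same C9–O cut as in the chosen route, but with ring D and C13 already in place. The forward key step is 5-exo opening of epoxide A2 ((13S)-8β,9β-epoxy-7β,13-dihydroxylabdan-15,16-olide) by its C13 hydroxyl.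
- The C13 carbinol carries three methylene arms and would have to be made beforehand in enantioenriched form, for example by asymmetric epoxidation of a 2-substituted allylic alcohol (Ti(OiPr)4/tartrate), cyanide opening and lactonisation. That is four to five extra steps.
- The β-hydroxy lactone dehydrates easily and cannot be carried through the organolithium coupling.
- The chosen plan replaces this fragment by a purchased achiral ketone and postpones C13 to the last step.

**Alternative 3:** Cut C13–C14 and C15–C16. The forward key step is [2+2] cycloaddition of dichloroketene to the exocyclic enol ether A3 (9α,13-epoxy-8β-hydroxy-14,15-dinorlabd-13(16)-en-7-one), giving dichlorocyclobutanone A4. A chlorine-directed Baeyer–Villiger oxidation and dechlorination would follow.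
- C13 would be fixed by the face of ketene approach, controlled only across the ring oxygen by C8 versus C10. This is a weak and unpredictable bias.
- A3 again needs the free 9α-alcohol (plus an alkyne cycloisomerisation), its 8-hydroxyl must be masked from the ketene, and the exocyclic enol ether isomerises easily.
- The chosen plan reaches the same kind of cyclobutanone from a catalogue compound and sets C13 with a catalyst whose antipode can be chosen.

Key step: step 9

**Remarks.**
- Labdane numbering is used throughout. "15,16-Cyclolabdane" means the labdane skeleton with an added C15–C16 bond, that is, a cyclobutane made of C13, C14, C15 and C16.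
- Assumption: ketone 5 is taken as a catalogue compound.
- The cis relation of the two cyclobutane oxygens in 7–13 is drawn for the expected major isomer. It is erased in step 8, so both isomers converge.
- The antipode of the catalyst in step 9 cannot be predicted on paper. It is to be fixed by running both.

## Route

Step 1
Reactants: 1 (+)-sclareolide
Product: 2 methyl 13,14,15,16-tetranorlabd-8-en-12-oate
Conditions: conc. H2SO4, MeOH, reflux
Reagents that add atoms: methanol, CO
Why: Acid-catalysed lactone methanolysis with E1 loss of the tertiary C8 oxygen; under these equilibrating conditions the tetrasubstituted 8(9)-olefin should be the thermodynamic product, and C5 and C10 are not touched.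

Step 2
Reactants: 2 methyl 13,14,15,16-tetranorlabd-8-en-12-oate
Product: 3 13,14,15,16-tetranorlabd-8-en-12-ol
Conditions: LiAlH4, THF, 0 °C to rt
Reagents that add atoms: none
Why: Hydride reduction of the ester to the primary alcohol; the isolated tetrasubstituted olefin is inert.

Step 3
Reactants: 3 13,14,15,16-tetranorlabd-8-en-12-ol
Product: 4 12-iodo-13,14,15,16-tetranorlabd-8-ene
Conditions: I2, PPh3, imidazole, CH2Cl2, 0 °C to rt
Reagents that add atoms: iodine, II
Why: Appel-type iodination by SN2 displacement of the oxyphosphonium at the primary C12; no stereocentre is involved.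

Step 4
Reactants: 4 12-iodo-13,14,15,16-tetranorlabd-8-ene; 5 3-[(tert-butyldimethylsilyl)oxy]cyclobutan-1-one
Product: 8 15-(tert-butyldimethylsilyloxy)-13-(trimethylsilyloxy)-15,16-cyclolabd-8-ene, via alkyllithium 6 (not isolated), via lithium alkoxide 7 (not isolated)
Conditions: t-BuLi (2.1 equiv), Et2O–pentane, −78 °C; then 5, −78 °C; then TMSCl, −78 °C to rt
Reagents that add atoms: chlorotrimethylsilane, C[Si](C)(C)Cl
Why: Iodine–lithium exchange, 1,2-addition to the strained ketone (forming C12–C13) and O-silylation in one flask; the nucleophile should enter trans to the silyloxy group, but this cis/trans relation is erased in step 8. The TMS ether keeps the tertiary alcohol out of the next oxidation.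

Step 5
Reactants: 8 15-(tert-butyldimethylsilyloxy)-13-(trimethylsilyloxy)-15,16-cyclolabd-8-ene
Product: 9 15-(tert-butyldimethylsilyloxy)-13-(trimethylsilyloxy)-15,16-cyclolabd-8-en-7-one
Conditions: CrO3, 3,5-dimethylpyrazole, CH2Cl2, −20 °C
Reagents that add atoms: chromium trioxide, O=[Cr](=O)=O
Why: Allylic oxidation by the hexavalent chromium–pyrazole complex at the ring methylene C7, the most accessible allylic C–H (C11 is flanked by C9/C10 and C12, C17 is a methyl); the silyl ether prevents chromate-mediated oxidative cyclisation of the bishomoallylic alcohol.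

Step 6
Reactants: 9 15-(tert-butyldimethylsilyloxy)-13-(trimethylsilyloxy)-15,16-cyclolabd-8-en-7-one
Product: 11 15,16-cyclolabd-8-ene-7β,13,15-triol, via allylic alcohol 10 (not isolated)
Conditions: NaBH4, CeCl3·7H2O, MeOH, −20 to 0 °C; then TBAF, THF, rt
Reagents that add atoms: none
Why: Luche 1,2-reduction with axial hydride delivery from the α face should give the pseudo-equatorial 7β-alcohol (as cholest-4-en-3-one gives the 3β-ol); fluoride then removes both silyl ethers.

Step 7
Reactants: 11 15,16-cyclolabd-8-ene-7β,13,15-triol
Product: 13 9α,13-epoxy-15,16-cyclolabdane-7β,8β,15-triol, via 8β,9β-epoxide 12 (not isolated)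
Conditions: VO(acac)2 (5 mol %), t-BuOOH (decane), CH2Cl2, 0 °C to rt; then CSA (10 mol %), rt
Reagents that add atoms: tert-butyl hydroperoxide, CC(C)(C)OO
Why: Hydroxyl-directed epoxidation: the pentavalent vanadium alkylperoxide bound to the allylic 7β-OH delivers oxygen to the β face of the tetrasubstituted olefin, as 3β-hydroxy-Δ4-steroids give β-epoxides in spite of the angular methyl. Acid then promotes the 5-exo-tet epoxy-alcohol cyclisation: O13 attacks C9 from the α face, axially and with inversion (Fürst–Plattner), so C9 (O α, C11 β) and C8 (OH β, Me α) are set together; attack at C8 would be 6-endo and equatorial.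

Step 8
Reactants: 13 9α,13-epoxy-15,16-cyclolabdane-7β,8β,15-triol
Product: 14 9α,13-epoxy-8β-hydroxy-15,16-cyclolabdane-7,15-dione
Conditions: Dess–Martin periodinane, CH2Cl2, 0 °C to rt
Reagents that add atoms: none
Why: Dess–Martin oxidation of both secondary carbinols (C7 and C15); the tertiary 8-OH cannot be oxidised and a secondary/tertiary diol should give the α-ketol without glycol cleavage. With C15 now sp2 the cyclobutane is locally symmetric and C13 is no longer a stereo element.

Step 9
Reactants: 14 9α,13-epoxy-8β-hydroxy-15,16-cyclolabdane-7,15-dione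
Product: 15 (5S,8R,9S,10S,13S)-9α,13-epoxy-8β-hydroxy-7-oxolabdan-15,16-olide
Conditions: chiral phosphoric acid (R)- or (S)-H8-TRIP (10 mol %, antipode chosen for C16 migration), 30% aq. H2O2, CHCl3, −40 °C
Reagents that add atoms: hydrogen peroxide, OO
Why: Catalytic asymmetric Baeyer–Villiger oxidation: the chiral acid activates the strained ketone and H2O2 by hydrogen bonding, peroxide adds to C15 to give the Criegee adduct, and the α-methylene anti-periplanar to the O–O bond migrates to oxygen with retention. The closest known reaction type is the desymmetrising Baeyer–Villiger oxidation of prochiral 3-substituted and 3,3-disubstituted cyclobutanones to β-substituted γ-butyrolactones with chiral Brønsted acids or chiral metal Lewis acids and H2O2 or peracids, and with Baeyer–Villiger monooxygenases. No ring is closed; the four-membered ring is expanded to the five-membered lactone by a 1,2-shift, a formal insertion of one oxygen atom between C15 and C16. The only new stereocentre is C13, fixed by which of the two diastereotopic methylenes migrates. This is controlled by the catalyst pocket, because the nearest substrate stereocentre (C9) is three bonds from the migrating carbons and its substituents C8 and C10 point away from C15; the antipode that selects the methylene on the C10 face of ring C (C16) is used. The step needs chemoselectivity against the C7 ketone: the cyclobutanone reacts through strain release, while C7 is a six-ring ketone next to the fully substituted C8 and should be inert to cold aqueous H2O2. The conditions are weakly acidic and never basic, so the tertiary alcohol, the ether and the product β-alkoxy lactone (E1cB opening at C13) should survive.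

## Compound list

1 | (+)-sclareolide | CC1(C)CCC[C@@]2(C)[C@H]1CC[C@@]1(C)OC(=O)C[C@H]21 | starting material
2 | methyl 13,14,15,16-tetranorlabd-8-en-12-oate | CC1(C)CCC[C@@]2(C)[C@H]1CCC(C)=C2CC(=O)OC | intermediate
3 | 13,14,15,16-tetranorlabd-8-en-12-ol | CC1(C)CCC[C@@]2(C)[C@H]1CCC(C)=C2CCO | intermediate
4 | 12-iodo-13,14,15,16-tetranorlabd-8-ene | CC1(C)CCC[C@@]2(C)[C@H]1CCC(C)=C2CCI | intermediate
5 | 3-[(tert-butyldimethylsilyl)oxy]cyclobutan-1-one | CC(C)(C)[Si](C)(C)OC1CC(=O)C1 | starting material
6 | (13,14,15,16-tetranorlabd-8-en-12-yl)lithium | CC1(C)CCC[C@@]2(C)[C@H]1CCC(C)=C2CC[Li] | intermediate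
7 | lithium 15-(tert-butyldimethylsilyloxy)-15,16-cyclolabd-8-en-13-olate (13-O and 15-O cis) | CC1(C)CCC[C@@]2(C)[C@H]1CCC(C)=C2CC[C@]1(O[Li])C[C@@H](O[Si](C)(C)C(C)(C)C)C1 | intermediate
8 | 15-(tert-butyldimethylsilyloxy)-13-(trimethylsilyloxy)-15,16-cyclolabd-8-ene (13-O and 15-O cis) | CC1(C)CCC[C@@]2(C)[C@H]1CCC(C)=C2CC[C@]1(O[Si](C)(C)C)C[C@@H](O[Si](C)(C)C(C)(C)C)C1 | intermediate
9 | 15-(tert-butyldimethylsilyloxy)-13-(trimethylsilyloxy)-15,16-cyclolabd-8-en-7-one | CC1(C)CCC[C@@]2(C)[C@H]1CC(=O)C(C)=C2CC[C@]1(O[Si](C)(C)C)C[C@@H](O[Si](C)(C)C(C)(C)C)C1 | intermediate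
10 | 15-(tert-butyldimethylsilyloxy)-13-(trimethylsilyloxy)-15,16-cyclolabd-8-en-7β-ol | CC1(C)CCC[C@@]2(C)[C@H]1C[C@H](O)C(C)=C2CC[C@]1(O[Si](C)(C)C)C[C@@H](O[Si](C)(C)C(C)(C)C)C1 | intermediate
11 | 15,16-cyclolabd-8-ene-7β,13,15-triol (13-OH and 15-OH cis) | CC1(C)CCC[C@@]2(C)[C@H]1C[C@H](O)C(C)=C2CC[C@]1(O)C[C@@H](O)C1 | intermediate
12 | 8β,9β-epoxy-15,16-cyclolabdane-7β,13,15-triol | CC1(C)CCC[C@@]2(C)[C@H]1C[C@H](O)[C@]3(C)O[C@]23CC[C@]1(O)C[C@@H](O)C1 | intermediate
13 | 9α,13-epoxy-15,16-cyclolabdane-7β,8β,15-triol (15-OH cis to the ring C oxygen) | CC1(C)CCC[C@@]2(C)[C@H]1C[C@H](O)[C@](C)(O)[C@]21CC[C@@]2(C[C@@H](O)C2)O1 | intermediate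
14 | 9α,13-epoxy-8β-hydroxy-15,16-cyclolabdane-7,15-dione | CC1(C)CCC[C@@]2(C)[C@H]1CC(=O)[C@](C)(O)[C@]21CCC2(CC(=O)C2)O1 | intermediate
15 | (5S,8R,9S,10S,13S)-9α,13-epoxy-8β-hydroxy-7-oxolabdan-15,16-olide (CNP0208728.2) | CC1(C)CCC[C@@]2(C)[C@H]1CC(=O)[C@](C)(O)[C@]21CC[C@]2(COC(=O)C2)O1 | target

## Step count and risks

Total: 9 steps. Longest linear sequence: 9 steps (1 to 15); ketone 5 enters as purchased in step 4.

**Step 9 (key step).** What may go wrong: insufficient discrimination between the two α-methylenes by the catalyst on a substrate whose own chirality is remote, giving both C13 epimers. A slow reaction at −40 °C with competing uncatalysed insertion is also possible. Fallback (sets out from 14, returns at 15): oxidation of 14 with an achiral peracid (mCPBA, CH2Cl2, 0 °C) should give 15 together with its C13 epimer F1. After separation, F1 is treated briefly with catalytic DBU in MeCN. This opens ring C by β-elimination to the 9α-hydroxy butenolide F2, which re-closes by oxa-Michael addition to a mixture containing 15, and the cycle is repeated. Contact with base is kept short because F2 is a β-hydroxy ketone.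

**Step 7.** What may go wrong: epoxidation on the α face or re-oxidation of the pseudo-equatorial allylic alcohol to the enone. During the acid step, ionisation at C9 could be followed by migration of the C10 methyl, or the epoxy alcohol could undergo a semipinacol shift, instead of capture by O13. Fallback (sets out from 9, returns at 14):
- K2CO3/MeOH removes the TMS ether to give hydroxy enone F3.
- KHMDS (THF, −78 to 0 °C) triggers 5-exo-trig oxa-Michael addition of O13 to C9 from the α face to give potassium enolate F4.
- F4 is hydroxylated at C8 in the same flask with 2-(phenylsulfonyl)-3-phenyloxaziridine to give ketol silyl ether F5.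
- TBAF gives cyclobutanol F6, and Dess–Martin oxidation gives 14.

This path needs no β-epoxide and no cation at C9. Its price is that the C8 configuration rests on approach of the oxidant anti to the axial C9–O bond and is not stereospecific.

**Step 5.** What may go wrong: competing oxidation at C11 or C17, loss of the tertiary TMS ether followed by oxidative cyclisation, or low conversion with a hindered tetrasubstituted olefin. Fallback (sets out from 8, returns at 9): allylic hydroxylation by the ene/[2,3]-shift mechanism (catalytic SeO2, t-BuOOH, CH2Cl2) should give the 7α-alcohol F7, which is oxidised to 9 with MnO2 or Dess–Martin periodinane.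

**Step 4.** What may go wrong: enolisation of the cyclobutanone by the basic alkyllithium with β-elimination of silanolate, or incomplete silylation of the tertiary alkoxide. Fallback (sets out from 4 and 5, returns at 8): single-electron Barbier coupling of 4 and 5 with SmI2 (THF–HMPA, rt) under essentially non-basic conditions gives tertiary alcohol F8, which is silylated with N-(trimethylsilyl)imidazole to give 8.

## Further compounds

F1 | step 9 | (13R)-9α,13-epoxy-8β-hydroxy-7-oxolabdan-15,16-olide (C13 epimer of 15) | CC1(C)CCC[C@@]2(C)[C@H]1CC(=O)[C@](C)(O)[C@]21CC[C@@]2(COC(=O)C2)O1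
F2 | step 9 | 8β,9α-dihydroxy-7-oxolabd-13-en-15,16-olide | CC1(C)CCC[C@@]2(C)[C@H]1CC(=O)[C@](C)(O)[C@]2(O)CCC1=CC(=O)OC1
F3 | step 7 | 15-(tert-butyldimethylsilyloxy)-13-hydroxy-15,16-cyclolabd-8-en-7-one | CC1(C)CCC[C@@]2(C)[C@H]1CC(=O)C(C)=C2CC[C@]1(O)C[C@@H](O[Si](C)(C)C(C)(C)C)C1
F4 | step 7 | potassium 15-(tert-butyldimethylsilyloxy)-9α,13-epoxy-15,16-cyclolabd-7-en-7-olate | CC1(C)CCC[C@@]2(C)[C@H]1CC(O[K])=C(C)[C@]21CC[C@@]2(C[C@@H](O[Si](C)(C)C(C)(C)C)C2)O1
F5 | step 7 | 15-(tert-butyldimethylsilyloxy)-9α,13-epoxy-8β-hydroxy-15,16-cyclolabdan-7-one | CC1(C)CCC[C@@]2(C)[C@H]1CC(=O)[C@](C)(O)[C@]21CC[C@@]2(C[C@@H](O[Si](C)(C)C(C)(C)C)C2)O1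
F6 | step 7 | 9α,13-epoxy-8β,15-dihydroxy-15,16-cyclolabdan-7-one | CC1(C)CCC[C@@]2(C)[C@H]1CC(=O)[C@](C)(O)[C@]21CC[C@@]2(C[C@@H](O)C2)O1
F7 | step 5 | 15-(tert-butyldimethylsilyloxy)-13-(trimethylsilyloxy)-15,16-cyclolabd-8-en-7α-ol | CC1(C)CCC[C@@]2(C)[C@H]1C[C@@H](O)C(C)=C2CC[C@]1(O[Si](C)(C)C)C[C@@H](O[Si](C)(C)C(C)(C)C)C1
F8 | step 4 | 15-(tert-butyldimethylsilyloxy)-15,16-cyclolabd-8-en-13-ol | CC1(C)CCC[C@@]2(C)[C@H]1CCC(C)=C2CC[C@]1(O)C[C@@H](O[Si](C)(C)C(C)(C)C)C1
A1 | alternative 1 | 8β,9α-dihydroxy-7-oxolabd-13-en-15,16-olide | CC1(C)CCC[C@@]2(C)[C@H]1CC(=O)[C@](C)(O)[C@]2(O)CCC1=CC(=O)OC1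
A2 | alternative 2 | (13S)-8β,9β-epoxy-7β,13-dihydroxylabdan-15,16-olide | CC1(C)CCC[C@@]2(C)[C@H]1C[C@H](O)[C@]3(C)O[C@]23CC[C@@]1(O)COC(=O)C1
A3 | alternative 3 | 9α,13-epoxy-8β-hydroxy-14,15-dinorlabd-13(16)-en-7-one | CC1(C)CCC[C@@]2(C)[C@H]1CC(=O)[C@](C)(O)[C@]21CCC(=C)O1
A4 | alternative 3 | 14,14-dichloro-9α,13-epoxy-8β-hydroxy-15,16-cyclolabdane-7,15-dione (CCl2 on the C8 face of ring C) | CC1(C)CCC[C@@]2(C)[C@H]1CC(=O)[C@](C)(O)[C@]21CC[C@]2(CC(=O)C2(Cl)Cl)O1
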